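With C1 as the ester carbon, the 1,2-dioxane is disconnected at the O–C6 bond. The key step exploits the fully substituted C6–O centre of the peroxide ring (CH3, ring C5, chain C7), which lies 1,4 to C3–O: a C3 hydroperoxide opens a tethered (R)-2-methyl-2-alkyl oxirane at its tertiary carbon with inversion, closing the ring (6-exo), setting C6 independently of C3 and releasing the C7 hydroxymethyl handle in one operation. The precursor holds the syn C2/C3 array (anti-crotylation, then invertive perhydrolysis of a mesylate), the glycidol-derived epoxide and an acid-stable TBDPS ether at C1. The trienyl chain is joined afterwards by B-alkyl Suzuki coupling; C1 is oxidised last.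

Key step: step 10

Assumption: the facial preference of the binaphthyl phosphoric acid catalyst with this aliphatic aldehyde is taken to follow the sense known for aromatic aldehydes (the (R)-acid delivers the allyl unit to the Re face), so the (S)-acid is specified to obtain Si-face addition.

Step 1
Reactants: 1 (S)-2-methylglycidol; 2 allylmagnesium bromide
Product: 3 (2R)-2-methylhex-5-ene-1,2-diol
Conditions: 2 (3 equiv), CuI (10 mol %), THF, −30 → 0 °C; sat. aq. NH4Cl
Reagents that add atoms: none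
Why: Copper-catalysed Grignard opening of the epoxide (SN2 at the unhindered CH2) leaves the C–O bond of the quaternary carbon untouched, so the stereocentre is carried over unchanged, and a Payne rearrangement of the intermediate alkoxide would be degenerate and lead to the same diol.

Step 2
Reactants: 3 (2R)-2-methylhex-5-ene-1,2-diol
Product: 4 (4R)-4-(but-3-en-1-yl)-2,2,4-trimethyl-1,3-dioxolane
Conditions: 2,2-dimethoxypropane, pyridinium p-toluenesulfonate (cat.), CH2Cl2, rt
Reagents that add atoms: 2,2-dimethoxypropane, COC(C)(C)OC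
Why: Acid-catalysed transketalisation ties the primary and the tertiary hydroxyl into a dioxolane, which prevents lactol formation once the aldehyde is unveiled.

Step 3
Reactants: 4 (4R)-4-(but-3-en-1-yl)-2,2,4-trimethyl-1,3-dioxolane
Product: 6 3-[(4R)-2,2,4-trimethyl-1,3-dioxolan-4-yl]propanal, via ozonide 5 (not isolated)
Conditions: O3, CH2Cl2, −78 °C; PPh3, −78 °C → rt
Reagents that add atoms: ozone, [O-][O+]=O
Why: Ozonolysis of the monosubstituted alkene with reductive work-up should give the aldehyde cleanly, the ketal and the quaternary centre being inert.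

Step 4
Reactants: 6 3-[(4R)-2,2,4-trimethyl-1,3-dioxolan-4-yl]propanal; 7 (E)-crotylboronic acid pinacol ester
Product: 9 (3S,4R)-3-methyl-6-[(4R)-2,2,4-trimethyl-1,3-dioxolan-4-yl]hex-1-en-4-ol, via boronate 8 (not isolated)
Conditions: 7 (1.3 equiv), (S)-3,3'-bis(2,4,6-triisopropylphenyl)-1,1'-binaphthyl-2,2'-diyl hydrogen phosphate (5 mol %), 4 Å MS, toluene, −30 °C; aq. NaHCO3
Reagents that add atoms: none
Why: Chiral phosphoric acid-catalysed crotylboration runs through a closed chair transition state in which the E-crotyl geometry fixes the 3,4-anti relationship and the (S)-acid should direct addition to the Si face of the aldehyde (reagent control, the remote dioxolane centre being a spectator); any minor facial isomer is a diastereomer that can be removed at the cyclic stage.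

Step 5
Reactants: 9 (3S,4R)-3-methyl-6-[(4R)-2,2,4-trimethyl-1,3-dioxolan-4-yl]hex-1-en-4-ol
Product: 11 (2S,3R)-2-methyl-5-[(4R)-2,2,4-trimethyl-1,3-dioxolan-4-yl]pentane-1,3-diol, via ozonide 10 (not isolated)
Conditions: O3, CH2Cl2, −78 °C; NaBH4, MeOH, −78 °C → rt
Reagents that add atoms: ozone, [O-][O+]=O
Why: Ozonolysis with borohydride work-up turns the vinyl group into the C1 hydroxymethyl group without passing through an isolable, epimerisable β-hydroxy aldehyde.

Step 6
Reactants: 11 (2S,3R)-2-methyl-5-[(4R)-2,2,4-trimethyl-1,3-dioxolan-4-yl]pentane-1,3-diol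
Product: 12 (2S,3R)-1-[(tert-butyldiphenylsilyl)oxy]-2-methyl-5-[(4R)-2,2,4-trimethyl-1,3-dioxolan-4-yl]pentan-3-ol
Conditions: TBDPSCl (1.05 equiv), imidazole, CH2Cl2, 0 °C
Reagents that add atoms: tert-butyl(chloro)diphenylsilane, CC(C)(C)[Si](Cl)(c1ccccc1)c1ccccc1
Why: Silylation with the bulky chloride is selective for the primary hydroxyl, and the TBDPS ether is chosen because it survives both the ketal hydrolysis and the acid of the ring closure.

Step 7
Reactants: 12 (2S,3R)-1-[(tert-butyldiphenylsilyl)oxy]-2-methyl-5-[(4R)-2,2,4-trimethyl-1,3-dioxolan-4-yl]pentan-3-ol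
Product: 13 (2R,5R,6S)-7-[(tert-butyldiphenylsilyl)oxy]-2,6-dimethylheptane-1,2,5-triol
Conditions: AcOH/H2O/THF (3:1:1), 45 °C
Reagents that add atoms: none
Why: Mild acid hydrolysis of the terminal acetonide should leave the TBDPS ether intact.

Step 8
Reactants: 13 (2R,5R,6S)-7-[(tert-butyldiphenylsilyl)oxy]-2,6-dimethylheptane-1,2,5-triol
Product: 15 (2S,3R)-1-[(tert-butyldiphenylsilyl)oxy]-2-methyl-5-[(2R)-2-methyloxiran-2-yl]pentan-3-yl methanesulfonate, via bis-mesylate 14 (not isolated)
Conditions: MsCl (2.3 equiv), Et3N, CH2Cl2, −20 → 0 °C; solvent exchange; K2CO3, MeOH, 0 °C → rt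
Reagents that add atoms: methanesulfonyl chloride, CS(=O)(=O)Cl
Why: Sulfonylation takes the primary and the secondary hydroxyl but not the tertiary one, and base then closes the oxirane by 3-exo-tet displacement of the primary mesylate (intramolecular Williamson reaction, far faster than 5-exo attack on the β-branched secondary mesylate), which keeps the quaternary configuration and never exposes a free C3 hydroxyl next to the epoxide.

Step 9
Reactants: 15 (2S,3R)-1-[(tert-butyldiphenylsilyl)oxy]-2-methyl-5-[(2R)-2-methyloxiran-2-yl]pentan-3-yl methanesulfonate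
Product: 16 tert-butyl{[(2S,3S)-3-hydroperoxy-2-methyl-5-[(2R)-2-methyloxiran-2-yl]pentyl]oxy}diphenylsilane
Conditions: 50% aq. H2O2 (excess), KOH, THF/MeOH, 0 °C → rt
Reagents that add atoms: hydrogen peroxide, OO
Why: SN2 perhydrolysis of the secondary mesylate by the hydroperoxide anion proceeds with inversion and so converts the anti C2/C3 array into the syn hydroperoxide, while under base the epoxide is shielded because its exo position is tertiary and its CH2 is neopentyl-like.

Step 10
Reactants: 16 tert-butyl{[(2S,3S)-3-hydroperoxy-2-methyl-5-[(2R)-2-methyloxiran-2-yl]pentyl]oxy}diphenylsilane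
Product: 17 {(3S,6S)-6-[(2S)-1-[(tert-butyldiphenylsilyl)oxy]propan-2-yl]-3-methyl-1,2-dioxan-3-yl}methanol
Conditions: Sc(OTf)3 (10 mol %), CH2Cl2, −20 → 0 °C
Reagents that add atoms: none
Why: Sc(OTf)3 coordinates the oxirane oxygen and lengthens its bond to the tertiary carbon C6, which the terminal hydroperoxide oxygen attacks from the rear in a loose SN2-type displacement. The closest known reaction type is the acid-promoted intramolecular opening of epoxides by hydroperoxides (and by hydroxyl groups in polyether synthesis) at the more substituted carbon with inversion. The 1,2-dioxane closes in the 6-exo-tet mode, the 7-endo attack at the CH2 carbon being disfavoured by ring size and by the Markovnikov bias of the activated 2,2-disubstituted epoxide. The new C6 stereocentre is controlled by the (R) configuration of the glycidol-derived epoxide, transferred by stereospecific inversion, so no induction from C3 is needed. The step requires attack at C6 and substitution ahead of ionisation, hydride shift or elimination; the tethered nucleophile, the non-ionising solvent, the low temperature and the absence of alkenes or other internal nucleophiles should secure this. The epoxide oxygen is released as the primary C7 hydroxyl, and the TBDPS ether is inert to the catalyst.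

Step 11
Reactants: 17 {(3S,6S)-6-[(2S)-1-[(tert-butyldiphenylsilyl)oxy]propan-2-yl]-3-methyl-1,2-dioxan-3-yl}methanol
Product: 18 (3S,6S)-6-[(2S)-1-[(tert-butyldiphenylsilyl)oxy]propan-2-yl]-3-methyl-1,2-dioxane-3-carbaldehyde
Conditions: Dess–Martin periodinane, NaHCO3, CH2Cl2, 0 °C → rt
Reagents that add atoms: none
Why: Dess–Martin oxidation is neutral and non-reducing, and the resulting aldehyde has no α-hydrogen, so neither the peroxide nor the quaternary centre is at risk.

Step 12
Reactants: 18 (3S,6S)-6-[(2S)-1-[(tert-butyldiphenylsilyl)oxy]propan-2-yl]-3-methyl-1,2-dioxane-3-carbaldehyde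
Product: 19 tert-butyl{(2S)-2-[(3S,6S)-6-ethenyl-6-methyl-1,2-dioxan-3-yl]propoxy}diphenylsilane
Conditions: Ph3PCH3Br, KN(SiMe3)2, THF, −78 → 0 °C
Reagents that add atoms: methyltriphenylphosphonium bromide, C[P+](c1ccccc1)(c1ccccc1)c1ccccc1.[Br-]
Why: Wittig methylenation of the non-enolisable aldehyde with a salt-free ylide at low temperature should be faster than any attack of the ylide on the dialkyl peroxide.

Step 13
Reactants: 20 1-(trimethylsilyl)propyne; 21 geranyl chloride
Product: 23 [(5E)-6,10-dimethylundeca-5,9-dien-1-yn-1-yl]trimethylsilane, via propargyllithium 22 (not isolated)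
Conditions: n-BuLi, THF, −78 → −20 °C; 21, −78 °C → rt
Reagents that add atoms: none
Why: The propargylic lithium reagent alkylates the primary allylic chloride by direct SN2 substitution, which keeps the E geometry of the geranyl unit.

Step 14
Reactants: 23 [(5E)-6,10-dimethylundeca-5,9-dien-1-yn-1-yl]trimethylsilane
Product: 24 (5E)-6,10-dimethylundeca-5,9-dien-1-yne
Conditions: K2CO3, MeOH, rt
Reagents that add atoms: none
Why: Methoxide-mediated protodesilylation of the alkynylsilane is selective for the C(sp)–Si bond.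

Step 15
Reactants: 24 (5E)-6,10-dimethylundeca-5,9-dien-1-yne
Product: 26 (1E,5E)-1-iodo-2,6,10-trimethylundeca-1,5,9-triene, via alkenylalane 25 (not isolated)
Conditions: Me3Al (2.5 equiv), Cp2ZrCl2 (0.25 equiv), CH2Cl2, 0 °C → rt; I2, THF, −30 → 0 °C
Reagents that add atoms: trimethylaluminium, C[Al](C)C; iodine, II
Why: Negishi zirconium-catalysed carboalumination adds methyl and aluminium syn across the terminal alkyne with methyl at the internal carbon, and iodinolysis with retention gives the E-alkenyl iodide, the trisubstituted alkenes being untouched.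

Step 16
Reactants: 19 tert-butyl{(2S)-2-[(3S,6S)-6-ethenyl-6-methyl-1,2-dioxan-3-yl]propoxy}diphenylsilane; 26 (1E,5E)-1-iodo-2,6,10-trimethylundeca-1,5,9-triene
Product: 28 tert-butyl{(2S)-2-[(3S,6R)-6-methyl-6-[(3E,7E)-4,8,12-trimethyltrideca-3,7,11-trien-1-yl]-1,2-dioxan-3-yl]propoxy}diphenylsilane, via alkylborane 27 (not isolated)
Conditions: 9-BBN (1.5 equiv), THF, 0 °C → rt; then H2O, 26 (1.2 equiv), Pd(dppf)Cl2 (5 mol %), AsPh3 (5 mol %), Cs2CO3, DMF, rt
Reagents that add atoms: none
Why: 9-BBN adds to the vinyl group at the terminal carbon only (the boron ends up γ to the ring oxygen, so no β-elimination), and B-alkyl Suzuki–Miyaura coupling after oxidative addition of the alkenyl iodide to zerovalent palladium forms the C8–C9 bond at room temperature with retention of the E geometry.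

Step 17
Reactants: 28 tert-butyl{(2S)-2-[(3S,6R)-6-methyl-6-[(3E,7E)-4,8,12-trimethyltrideca-3,7,11-trien-1-yl]-1,2-dioxan-3-yl]propoxy}diphenylsilane
Product: 29 (2S)-2-[(3S,6R)-6-methyl-6-[(3E,7E)-4,8,12-trimethyltrideca-3,7,11-trien-1-yl]-1,2-dioxan-3-yl]propan-1-ol
Conditions: Bu4NF, AcOH, THF, rt
Reagents that add atoms: none
Why: Fluoride-mediated desilylation, buffered with acetic acid to suppress base-induced fragmentation of the peroxide, frees the C1 alcohol.

Step 18
Reactants: 29 (2S)-2-[(3S,6R)-6-methyl-6-[(3E,7E)-4,8,12-trimethyltrideca-3,7,11-trien-1-yl]-1,2-dioxan-3-yl]propan-1-ol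
Product: 31 (2R)-2-[(3S,6R)-6-methyl-6-[(3E,7E)-4,8,12-trimethyltrideca-3,7,11-trien-1-yl]-1,2-dioxan-3-yl]propanoic acid, via aldehyde 30 (not isolated)
Conditions: 2,2,6,6-tetramethylpiperidin-1-oxyl (0.2 equiv), PhI(OAc)2 (2.5 equiv), MeCN/H2O (1:1), rt
Reagents that add atoms: water, O
Why: Nitroxyl-catalysed oxidation with the iodane takes the primary alcohol through the aldehyde hydrate to the acid under weakly acidic, chlorine-free conditions that spare the trisubstituted alkenes, the peroxide and the C2 stereocentre.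

Step 19
Reactants: 31 (2R)-2-[(3S,6R)-6-methyl-6-[(3E,7E)-4,8,12-trimethyltrideca-3,7,11-trien-1-yl]-1,2-dioxan-3-yl]propanoic acid
Product: 32 methyl (2R)-2-[(3S,6R)-6-methyl-6-[(3E,7E)-4,8,12-trimethyltrideca-3,7,11-trien-1-yl]-1,2-dioxan-3-yl]propanoate (CNP0145612.1)
Conditions: Me3SiCHN2, toluene/MeOH (4:1), 0 °C
Reagents that add atoms: (trimethylsilyl)diazomethane, C[Si](C)(C)C=[N+]=[N-]
Why: Diazoalkane esterification is neutral and base-free, so the β-peroxy ester is formed without risk of epimerisation at C2 or of retro-oxa-Michael ring opening.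

Compound list
1 | (S)-2-methylglycidol | C[C@]1(CO)CO1 | starting material
2 | allylmagnesium bromide | C=CC[Mg]Br | starting material
3 | (2R)-2-methylhex-5-ene-1,2-diol | C=CCC[C@@](C)(O)CO | intermediate
4 | (4R)-4-(but-3-en-1-yl)-2,2,4-trimethyl-1,3-dioxolane | C=CCC[C@]1(C)COC(C)(C)O1 | intermediate
5 | 3-{2-[(4R)-2,2,4-trimethyl-1,3-dioxolan-4-yl]ethyl}-1,2,4-trioxolane (ozonide, epimers at the trioxolane carbon) | O1COOC1CC[C@]1(C)COC(C)(C)O1 | intermediate
6 | 3-[(4R)-2,2,4-trimethyl-1,3-dioxolan-4-yl]propanal | O=CCC[C@]1(C)COC(C)(C)O1 | intermediate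
7 | (E)-crotylboronic acid pinacol ester | C/C=C/CB1OC(C)(C)C(C)(C)O1 | starting material
8 | 4,4,5,5-tetramethyl-2-{[(3S,4R)-3-methyl-6-[(4R)-2,2,4-trimethyl-1,3-dioxolan-4-yl]hex-1-en-4-yl]oxy}-1,3,2-dioxaborolane | C=C[C@H](C)[C@H](OB1OC(C)(C)C(C)(C)O1)CC[C@]1(C)COC(C)(C)O1 | intermediate
9 | (3S,4R)-3-methyl-6-[(4R)-2,2,4-trimethyl-1,3-dioxolan-4-yl]hex-1-en-4-ol | C=C[C@H](C)[C@H](O)CC[C@]1(C)COC(C)(C)O1 | intermediate
10 | (2R,3R)-2-(1,2,4-trioxolan-3-yl)-5-[(4R)-2,2,4-trimethyl-1,3-dioxolan-4-yl]pentan-3-ol (ozonide, epimers at the trioxolane carbon) | O1COOC1[C@H](C)[C@H](O)CC[C@]1(C)COC(C)(C)O1 | intermediate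
11 | (2S,3R)-2-methyl-5-[(4R)-2,2,4-trimethyl-1,3-dioxolan-4-yl]pentane-1,3-diol | OC[C@H](C)[C@H](O)CC[C@]1(C)COC(C)(C)O1 | intermediate
12 | (2S,3R)-1-[(tert-butyldiphenylsilyl)oxy]-2-methyl-5-[(4R)-2,2,4-trimethyl-1,3-dioxolan-4-yl]pentan-3-ol | CC(C)(C)[Si](c1ccccc1)(c1ccccc1)OC[C@H](C)[C@H](O)CC[C@]1(C)COC(C)(C)O1 | intermediate
13 | (2R,5R,6S)-7-[(tert-butyldiphenylsilyl)oxy]-2,6-dimethylheptane-1,2,5-triol | CC(C)(C)[Si](c1ccccc1)(c1ccccc1)OC[C@H](C)[C@H](O)CC[C@@](C)(O)CO | intermediate
14 | (2R,5R,6S)-7-[(tert-butyldiphenylsilyl)oxy]-2-hydroxy-2,6-dimethylheptane-1,5-diyl dimethanesulfonate | CC(C)(C)[Si](c1ccccc1)(c1ccccc1)OC[C@H](C)[C@H](OS(C)(=O)=O)CC[C@@](C)(O)COS(C)(=O)=O | intermediate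
15 | (2S,3R)-1-[(tert-butyldiphenylsilyl)oxy]-2-methyl-5-[(2R)-2-methyloxiran-2-yl]pentan-3-yl methanesulfonate | CC(C)(C)[Si](c1ccccc1)(c1ccccc1)OC[C@H](C)[C@H](OS(C)(=O)=O)CC[C@]1(C)CO1 | intermediate
16 | tert-butyl{[(2S,3S)-3-hydroperoxy-2-methyl-5-[(2R)-2-methyloxiran-2-yl]pentyl]oxy}diphenylsilane | CC(C)(C)[Si](c1ccccc1)(c1ccccc1)OC[C@H](C)[C@@H](OO)CC[C@]1(C)CO1 | intermediate
17 | {(3S,6S)-6-[(2S)-1-[(tert-butyldiphenylsilyl)oxy]propan-2-yl]-3-methyl-1,2-dioxan-3-yl}methanol | CC(C)(C)[Si](c1ccccc1)(c1ccccc1)OC[C@H](C)[C@@H]1CC[C@@](C)(CO)OO1 | intermediate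
18 | (3S,6S)-6-[(2S)-1-[(tert-butyldiphenylsilyl)oxy]propan-2-yl]-3-methyl-1,2-dioxane-3-carbaldehyde | CC(C)(C)[Si](c1ccccc1)(c1ccccc1)OC[C@H](C)[C@@H]1CC[C@@](C)(C=O)OO1 | intermediate
19 | tert-butyl{(2S)-2-[(3S,6S)-6-ethenyl-6-methyl-1,2-dioxan-3-yl]propoxy}diphenylsilane | CC(C)(C)[Si](c1ccccc1)(c1ccccc1)OC[C@H](C)[C@@H]1CC[C@@](C)(C=C)OO1 | intermediate
20 | 1-(trimethylsilyl)propyne | CC#C[Si](C)(C)C | starting material
21 | geranyl chloride | CC(C)=CCC/C(C)=C/CCl | starting material
22 | [3-(trimethylsilyl)prop-2-yn-1-yl]lithium | [Li]CC#C[Si](C)(C)C | intermediate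
23 | [(5E)-6,10-dimethylundeca-5,9-dien-1-yn-1-yl]trimethylsilane | C[Si](C)(C)C#CCC/C=C(\C)CCC=C(C)C | intermediate
24 | (5E)-6,10-dimethylundeca-5,9-dien-1-yne | C#CCC/C=C(\C)CCC=C(C)C | intermediate
25 | dimethyl[(1E,5E)-2,6,10-trimethylundeca-1,5,9-trien-1-yl]alumane | C[Al](C)/C=C(\C)CC/C=C(\C)CCC=C(C)C | intermediate
26 | (1E,5E)-1-iodo-2,6,10-trimethylundeca-1,5,9-triene | I/C=C(\C)CC/C=C(\C)CCC=C(C)C | intermediate
27 | 9-{2-[(3R,6S)-6-[(2S)-1-[(tert-butyldiphenylsilyl)oxy]propan-2-yl]-3-methyl-1,2-dioxan-3-yl]ethyl}-9-borabicyclo[3.3.1]nonane | CC(C)(C)[Si](c1ccccc1)(c1ccccc1)OC[C@H](C)[C@@H]1CC[C@@](C)(CCB2C3CCCC2CCC3)OO1 | intermediate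
28 | tert-butyl{(2S)-2-[(3S,6R)-6-methyl-6-[(3E,7E)-4,8,12-trimethyltrideca-3,7,11-trien-1-yl]-1,2-dioxan-3-yl]propoxy}diphenylsilane | CC(C)(C)[Si](c1ccccc1)(c1ccccc1)OC[C@H](C)[C@@H]1CC[C@@](C)(CC/C=C(\C)CC/C=C(\C)CCC=C(C)C)OO1 | intermediate
29 | (2S)-2-[(3S,6R)-6-methyl-6-[(3E,7E)-4,8,12-trimethyltrideca-3,7,11-trien-1-yl]-1,2-dioxan-3-yl]propan-1-ol | OC[C@H](C)[C@@H]1CC[C@@](C)(CC/C=C(\C)CC/C=C(\C)CCC=C(C)C)OO1 | intermediate
30 | (2R)-2-[(3S,6R)-6-methyl-6-[(3E,7E)-4,8,12-trimethyltrideca-3,7,11-trien-1-yl]-1,2-dioxan-3-yl]propanal | O=C[C@H](C)[C@@H]1CC[C@@](C)(CC/C=C(\C)CC/C=C(\C)CCC=C(C)C)OO1 | intermediate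
31 | (2R)-2-[(3S,6R)-6-methyl-6-[(3E,7E)-4,8,12-trimethyltrideca-3,7,11-trien-1-yl]-1,2-dioxan-3-yl]propanoic acid | OC(=O)[C@H](C)[C@@H]1CC[C@@](C)(CC/C=C(\C)CC/C=C(\C)CCC=C(C)C)OO1 | intermediate
32 | methyl (2R)-2-[(3S,6R)-6-methyl-6-[(3E,7E)-4,8,12-trimethyltrideca-3,7,11-trien-1-yl]-1,2-dioxan-3-yl]propanoate | COC(=O)[C@H](C)[C@@H]1CC[C@@](C)(CC/C=C(\C)CC/C=C(\C)CCC=C(C)C)OO1 | target

Total step count: 19. Longest linear sequence: 16 steps (steps 1–12 and 16–19); steps 13–15 prepare the alkenyl iodide in a side branch.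

Steps most likely to fail

Step 10. The activated 2,2-disubstituted epoxide may ionise before the hydroperoxide arrives, which would erode the stereochemical fidelity at C6 or divert material into hydride shift (Meinwald rearrangement) and elimination. The fallback reverses the order in which the two C–O bonds are made and sets out from 15. Intermolecular perhydrolysis of the epoxide with ethereal H2O2 and catalytic H3PMo12O40 in Et2O should open the tertiary carbon with inversion and give (2S,3R,6S)-1-[(tert-butyldiphenylsilyl)oxy]-6-hydroperoxy-7-hydroxy-2,6-dimethylheptan-3-yl methanesulfonate F1. Treatment of F1 with CsOH·H2O in DMF at 0 °C should then close the ring by 6-exo-tet displacement of the C3 mesylate by the more acidic tertiary hydroperoxide, with inversion at C3, and the route is rejoined at 17.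

Step 9. Substitution at the β-branched secondary carbon may be slow, so that E2 elimination, base-induced dehydration of the product hydroperoxide (Kornblum–DeLaMare reaction) or attack of peroxide anion on the epoxide become competitive. The fallback uses a protected, more nucleophilic peroxide in a dipolar aprotic medium and sets out from 15. 2-Methoxypropan-2-yl hydroperoxide F2, made by ozonolysis of 2,3-dimethylbut-2-ene in methanol, should displace the mesylate with inversion in the presence of CsOH·H2O in DMF at 0 °C to give the peroxyketal tert-butyl{[(2S,3S)-3-[(2-methoxypropan-2-yl)peroxy]-2-methyl-5-[(2R)-2-methyloxiran-2-yl]pentyl]oxy}diphenylsilane F3. Brief transketalisation of F3 with pyridinium p-toluenesulfonate in MeOH at 0 °C should release the hydroperoxide, and the route is rejoined at 16.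

Step 16. The O–O bond may be cleaved reductively by the borane or by zerovalent palladium, or transmetalation of the hindered alkylborane may be too slow. The fallback replaces the cross-coupling by olefination and chemoselective saturation and sets out from aldehyde 18. (2E,6E)-Farnesyl bromide and PPh3 in toluene should give triphenyl[(2E,6E)-3,7,11-trimethyldodeca-2,6,10-trien-1-yl]phosphonium bromide F4. Its ylide (n-BuLi, THF, −78 °C) should convert 18 by Wittig reaction into the 1,3-diene tert-butyl{(2S)-2-[(3S,6S)-6-methyl-6-[(3E,7E)-4,8,12-trimethyltrideca-1,3,7,11-tetraen-1-yl]-1,2-dioxan-3-yl]propoxy}diphenylsilane F5, as a mixture at the new double bond. Diimide (potassium azodicarboxylate, AcOH, MeOH, 0 °C), which leaves peroxides intact and reduces disubstituted alkenes much faster than trisubstituted ones, should saturate only the C7=C8 bond when the reaction is stopped at the dihydro stage, and the route is rejoined at 28.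

Further compounds
F1 | step 10 | (2S,3R,6S)-1-[(tert-butyldiphenylsilyl)oxy]-6-hydroperoxy-7-hydroxy-2,6-dimethylheptan-3-yl methanesulfonate | CC(C)(C)[Si](c1ccccc1)(c1ccccc1)OC[C@H](C)[C@H](OS(C)(=O)=O)CC[C@@](C)(CO)OO
F2 | step 9 | 2-methoxypropan-2-yl hydroperoxide | COC(C)(C)OO
F3 | step 9 | tert-butyl{[(2S,3S)-3-[(2-methoxypropan-2-yl)peroxy]-2-methyl-5-[(2R)-2-methyloxiran-2-yl]pentyl]oxy}diphenylsilane | CC(C)(C)[Si](c1ccccc1)(c1ccccc1)OC[C@H](C)[C@@H](OOC(C)(C)OC)CC[C@]1(C)CO1
F4 | step 16 | triphenyl[(2E,6E)-3,7,11-trimethyldodeca-2,6,10-trien-1-yl]phosphonium bromide | CC(C)=CCC/C(C)=C/CC/C(C)=C/C[P+](c1ccccc1)(c1ccccc1)c1ccccc1.[Br-]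
F5 | step 16 | tert-butyl{(2S)-2-[(3S,6S)-6-methyl-6-[(3E,7E)-4,8,12-trimethyltrideca-1,3,7,11-tetraen-1-yl]-1,2-dioxan-3-yl]propoxy}diphenylsilane | CC(C)(C)[Si](c1ccccc1)(c1ccccc1)OC[C@H](C)[C@@H]1CC[C@@](C)(C=C/C=C(\C)CC/C=C(\C)CCC=C(C)C)OO1
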